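## Analysis of the target

Preluffariellolide A (20) is a C25 diol made of a saturated six-membered carbocycle (C14–C19) and a thirteen-carbon chain (C1–C13) that holds three E-configured trisubstituted alkenes (C2=C3, C6=C7, C10=C11) and ends in a primary allylic alcohol at C1. The ring carries a gem-dimethyl group at C19, a tertiary carbinol at C15 (methyl and hydroxyl) and, between these two fully substituted carbons, the methine C14 to which C13 is attached. C14 (S) and C15 (S) are the only stereocentres; they are adjacent, and the C13 branch and the C15 hydroxyl lie on opposite faces of the ring, so C13 is cis to the C15 methyl. The tertiary alcohol ionises easily under acid, which would erase C15 and could start cationic cyclisation onto the 1,5-diene chain. The allylic alcohol and the alkenes do not tolerate peracids or hydrogenation either, so all oxidative and reductive work on the ring has to be finished before the chain is attached. The difficulty is twofold: two contiguous stereocentres, one a fully substituted oxygen-bearing carbon, must be set in absolute and relative terms in a ring with no other handle, and every bond made at C13 or C14 is made next to two fully substituted neighbours. The plan rests on the trans arrangement C13–C14–C15–O. If the C15 oxygen is replaced in thought by an acetyl carbon, the C14–C15 bond is the saturated image of an E-alkene carrying formyl on C14 and methyl plus acetyl on C15. The ring C14–C19 is then the cycloadduct of that alkene with a C16–C19 diene whose C19 terminus already holds both methyl groups.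

## Retrosynthetic reasoning

**C1–O and C13–S, last operations.** Target 20 is traced to its C1 silyl ether 19 and this to the C13 phenylsulfonyl compound 18. Both cuts remove auxiliary groups only. The forward steps, fluoride desilylation and reductive C–S cleavage, must leave the tertiary alcohol and the three alkenes alone, which they can because the sulfone is not allylic and no acid is involved.

**C12–C13.** Sulfone 18 is cut between C12 and C13 into the ring-bearing hydroxy sulfone 12 and the allylic bromide 16. This is the one chain bond that puts an activated electrophile (allylic C12) against a stabilised carbanion (C13). It also divides the molecule so that farnesol 13 supplies C1–C12 with all three E-alkenes already in place, while the ring piece holds both stereocentres. A cut at C13–C14 would require bond formation at the methine between two fully substituted carbons and would make C14 stereogenic during the coupling. The forward alkylation has to be C-selective in the presence of the free tertiary alkoxide and must keep the alkene geometry.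

**Bromide 16.** The C12–Br bond goes back to the allylic alcohol 15 and its C12–O bond to a C–H bond of the silyl ether 14, which comes from 13. Only the terminal trans methyl group of the farnesyl chain has to be functionalised, a known selectivity of allylic oxidation.

**C13–S.** Sulfone 12 is traced through sulfide 11 to diol 10 by cutting the C13–S bond. The primary hydroxyl of 10 can be activated selectively, since the tertiary one is inert, and no stereocentre is involved. The forward displacement must cope with a β-branched, hindered carbon.

**C15–O traced to C15–C.** Diol 10 comes from diacetate 9, and the tertiary acetate of 9 from the methyl ketone 8 by oxygen insertion into the C15–acetyl bond. This trades a tertiary alcohol, which cannot be made stereoselectively by addition to a ring ketone flanked as this one is, for a carbon substituent that a cycloaddition can place. The forward peracid oxidation must make C15, not methyl, migrate, and must do so with retention.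

**Oxidation state and unsaturation.** Keto acetate 8 is related to the cyclohexene 7 by hydrogenation, 7 to the alcohol 6 by acylation, and 6 to the keto aldehyde 5 by selective reduction of the formyl group. The order is fixed by compatibility: the aldehyde and the ring alkene must both be gone before the peracid is used.

**Ring bonds C14–C19 and C15–C16.** Keto aldehyde 5 is cut across these two bonds into diene 4 and the E-enal 3. This removes the ring, both stereocentres and both fully substituted carbons at once and leaves two achiral six-carbon pieces. Of the three possible cyclohexene disconnections, only this one places the gem-dimethyl group on a diene terminus and both carbonyl groups on the dienophile. The forward cycloaddition needs the orientation C16 to C15 and C19 to C14, the E geometry of 3 carried into the trans relation of formyl and acetyl, and one enantioface of 3 selected by a chiral boron Lewis acid.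

**Enal 3.** The C3=C2 alkene with its two carbonyl groups is the opened form of furan 1. Oxidative opening gives the cis isomer 2, which is isomerised to 3; diene 4 is bought.

## Alternatives that were turned down

**Alternative 1:** Ring taken from an arene and desymmetrised by epoxidation. The disconnection is the C15–O bond, traced to an oxirane across C15–C16 of the achiral diene A1, the triisopropylsilyl ether of (2,6-dimethylcyclohexa-2,5-dien-1-yl)methanol, which comes from a Birch reduction. In the forward key step a chiral ketone-derived dioxirane epoxidises one of the two enantiotopic trisubstituted alkenes of A1 on the face away from the CH2OSi group to give A2.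
- In favour: the C15–O bond is made directly with no carbon-to-oxygen migration, C14 and C15 are fixed in one oxygen transfer, and the required anti face is also the sterically open one, so substrate bias and target agree. On these points it is as good as or better than the chosen plan. Partial over-oxidation to the bis-epoxide could even raise the enantiomeric purity of A2.
- Against: A1 has only one methyl group at C19. The second must be added later by building a quaternary carbon next to C14 on a molecule that already carries the oxirane or the tertiary alcohol. The choice between the two alkenes rests wholly on the reagent. The oxirane must then be opened by hydride at C16 only, and the doubly allylic diene re-aromatises easily.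
- Comparison: the cycloaddition of the chosen plan delivers all ten ring-fragment carbons, gem-dimethyl group included, in one step and needs the catalyst only for facial selection.

**Alternative 2:** Chain grown enzymatically from a ring-bearing primer. The disconnections are C8–C9 and C4–C5. A trans-prenyltransferase would condense the allylic diphosphate A3 with two molecules of isopentenyl diphosphate A4 to give the diphosphate A5, which a phosphatase would convert into 20.
- In favour: the two new alkenes are formed with enzymatic E-fidelity, no protecting groups are needed, and the chain assembly is one operation. In that it beats the four-step coupling sequence of the chosen plan.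
- Against: the ring and its two stereocentres are not addressed at all. A3 must still be made as a single enantiomer, with its own E-alkene and a diphosphate, so the real problem is only moved. The enzyme would have to accept a primer whose far end is a bulky hydroxylated ring. An enzyme of the C20-forming class measures chain length, and two additions to a primer already fifteen carbons long go beyond what its pocket normally allows. Cost of A4 and scale add to this.
- Comparison: the chosen plan takes all three E-alkenes ready-made from 13, which matches the enzyme's main asset, and it solves the stereochemical problem itself.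

**Alternative 3:** Ring closed by an amine-catalysed aldol at C14–C15. The achiral keto aldehyde A6 (3,3-dimethyl-7-oxooctanal) would form an enamine at the aldehyde with a chiral secondary amino acid. C14 of the enamine would add to the C15 ketone in a 6-enolexo closure to give the hydroxy aldehyde A7.
- In favour: this is the shortest route. A7 is at the correct oxidation level at C13 and C15, and its reduction would give diol 10 directly, so steps 1–7 of the chosen plan would shrink to the synthesis of A6 plus two steps. On step economy it is clearly stronger.
- Against: the acceptor is an unactivated methyl ketone. The donor carbon C14 sits next to the quaternary C19, so a reversible reaction has to create two adjacent congested centres. A7 is a β-hydroxy aldehyde with a tertiary hydroxyl and can revert by retro-aldol cleavage, lose water under the amine catalyst, or epimerise at C14. Both the anti relation and the absolute configuration must come from the catalyst's transition state, and the reverse-polarity aldol (ketone as donor, aldehyde as acceptor) competes.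
- Comparison: the chosen plan offers an irreversible ring formation in which the trans relation is fixed by alkene geometry and the product has no β-hydroxy carbonyl lability, at the price of more steps.

Key step: step 2

Assumption: the catalyst antipode alone fixes the absolute configuration in step 2. Which antipode of the diphenylprolinol-derived oxazaborolidinium leads to 5 is assigned by correlation of the first sample at diol 10.

## Route

**Step 1**
Reactants: 1 2,3-dimethylfuran
Product: 3 (2E)-3-methyl-4-oxopent-2-enal, via (2Z)-3-methyl-4-oxopent-2-enal 2 (not isolated)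
Conditions: N-bromosuccinimide, NaHCO3, acetone/H2O (10:1), −15 °C; then pyridine, rt
Reagents that add atoms: water, O
Why: Oxidative ring opening of a furan (bromonium formation at C5, attack of water, loss of HBr, opening of the 2,5-dihydrofuran) gives the cis-enedicarbonyl 2; reversible conjugate addition of pyridine lets the C2–C3 bond rotate and drains 2 into the E isomer 3, in which acetyl and formyl are trans.

**Step 2**
Reactants: 3 (2E)-3-methyl-4-oxopent-2-enal; 4 4-methylpenta-1,3-diene
Product: 5 (1S,6S)-6-acetyl-2,2,6-trimethylcyclohex-3-ene-1-carbaldehyde
Conditions: tetrahydro-1-(2-methylphenyl)-3,3-diphenyl-1H,3H-pyrrolo[1,2-c][1,3,2]oxazaborole (C24H24BNO, 20 mol %, using the enantiomer that gives the (1S,6S)-adduct), (CF3SO2)2NH (18 mol %), 4 (5 equiv, slow addition), CH2Cl2, −78 → −20 °C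
Reagents that add atoms: none
Why: Lewis-acid-catalysed asymmetric Diels–Alder reaction; the closest known type is the cycloaddition of α,β-unsaturated aldehydes with acyclic dienes under triflimide-activated diarylprolinol-derived oxazaborolidinium catalysis. The boron centre binds the formyl oxygen, the less hindered of the two carbonyls, which lowers the LUMO and puts its largest coefficient on C15, the carbon β to the aldehyde. The unsubstituted diene terminus C16 has the largest HOMO coefficient and leaves tertiary allylic cation character at C19; it bonds first to C15, and the CMe2 terminus C19 closes onto the less hindered C14 in the same concerted but asynchronous suprafacial [4+2] event, so the six-membered ring is closed by cycloaddition with the C15–C16 and C14–C19 bonds formed on one face of each partner. The opposite orientation would join the two fully substituted carbons C15 and C19, so polarisation and steric demand point the same way, and binding at the ketone would activate only that disfavoured orientation. C14 and C15 are created together: their relative configuration (formyl trans to acetyl, cis to the C15 methyl) is copied from the E geometry of 3 by suprafacial addition and needs no control, and endo or exo approach is without consequence because neither diene terminus becomes stereogenic. The absolute configuration at both centres comes from the catalyst alone, whose aryl groups cover one enantioface of the bound enal so that the diene adds to the open face. The step therefore needs enantioface selectivity and enough rate: 4 must reach the s-cis conformer against the strain of its cis-methyl group and is prone to acid-induced oligomerisation, which is why it is used in excess, added slowly and kept cold.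

**Step 3**
Reactants: 5 (1S,6S)-6-acetyl-2,2,6-trimethylcyclohex-3-ene-1-carbaldehyde
Product: 6 1-[(1S,6S)-6-(hydroxymethyl)-1,5,5-trimethylcyclohex-3-en-1-yl]ethan-1-one
Conditions: NaBH4 (0.35 equiv), MeOH/CH2Cl2, −78 °C
Reagents that add atoms: none
Why: Chemoselective borohydride reduction: the formyl group reacts far faster than the methyl ketone on a quaternary carbon, and the cold, brief conditions should leave C14 (α to the aldehyde) unepimerised and avoid aldol closure between the acetyl methyl and the aldehyde; 6 may rest partly as its five-membered lactol, which does not matter for step 4.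

**Step 4**
Reactants: 6 1-[(1S,6S)-6-(hydroxymethyl)-1,5,5-trimethylcyclohex-3-en-1-yl]ethan-1-one
Product: 7 [(1S,6S)-6-acetyl-2,2,6-trimethylcyclohex-3-en-1-yl]methyl acetate
Conditions: Ac2O, pyridine, 4-(dimethylamino)pyridine (cat.), CH2Cl2, 0 °C → rt
Reagents that add atoms: acetic anhydride, CC(=O)OC(C)=O
Why: Nucleophile-catalysed acylation of the primary alcohol, which drains the open hydroxy ketone from any lactol; the acetate survives hydrogenation and peracid and leaves in step 7 together with the tertiary acetate, so protection costs no separate deprotection.

**Step 5**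
Reactants: 7 [(1S,6S)-6-acetyl-2,2,6-trimethylcyclohex-3-en-1-yl]methyl acetate
Product: 8 [(1S,2S)-2-acetyl-2,6,6-trimethylcyclohexyl]methyl acetate
Conditions: H2 (1 atm), 10% Pd/C, EtOAc, rt
Reagents that add atoms: none
Why: Heterogeneous catalytic hydrogenation of the cis-disubstituted ring alkene; no stereocentre is formed, ketone and ester are inert, and the alkene is removed before the peracid step, where it would be epoxidised.

**Step 6**
Reactants: 8 [(1S,2S)-2-acetyl-2,6,6-trimethylcyclohexyl]methyl acetate
Product: 9 (1S,2R)-2-[(acetyloxy)methyl]-1,3,3-trimethylcyclohexyl acetate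
Conditions: (CF3CO)2O, urea·H2O2, Na2HPO4, CH2Cl2, 0 °C → rt
Reagents that add atoms: trifluoroperacetic acid, OOC(=O)C(F)(F)F (made in the flask from trifluoroacetic anhydride and the hydrogen peroxide of its urea complex)
Why: Baeyer–Villiger oxidation: the peracid adds to the ketone and in the Criegee intermediate the tertiary C15 migrates in preference to methyl, with retention of configuration, so the C15–O bond appears exactly where the C15–acetyl bond was, trans to C13; the phosphate buffer keeps the tertiary acetate from ionising, and the descriptor at C14 changes to R only through the priority rules.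

**Step 7**
Reactants: 9 (1S,2R)-2-[(acetyloxy)methyl]-1,3,3-trimethylcyclohexyl acetate
Product: 10 (1S,2R)-2-(hydroxymethyl)-1,3,3-trimethylcyclohexan-1-ol
Conditions: LiAlH4, THF, 0 °C → rt; aqueous work-up
Reagents that add atoms: none
Why: Hydride reduction of both esters by acyl–oxygen cleavage; the C15–O bond is not touched, so the configuration set in steps 2 and 6 is kept.

**Step 8**
Reactants: 10 (1S,2R)-2-(hydroxymethyl)-1,3,3-trimethylcyclohexan-1-ol
Product: 11 (1S,2S)-1,3,3-trimethyl-2-[(phenylsulfanyl)methyl]cyclohexan-1-ol
Conditions: PhSSPh, PBu3, pyridine, 60 °C
Reagents that add atoms: diphenyl disulfide, c1ccccc1SSc1ccccc1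
Why: Hata-type thioetherification: phosphine and disulfide give a thiophosphonium salt that activates only the primary hydroxyl as an alkoxyphosphonium ion (the tertiary alcohol is too hindered), and thiophenolate displaces it at C13 by SN2; the β-branched carbon is slow, hence the heating, but no stereocentre is involved.

**Step 9**
Reactants: 11 (1S,2S)-1,3,3-trimethyl-2-[(phenylsulfanyl)methyl]cyclohexan-1-ol
Product: 12 (1S,2S)-2-[(benzenesulfonyl)methyl]-1,3,3-trimethylcyclohexan-1-ol
Conditions: 30% H2O2, (NH4)6Mo7O24·4H2O (cat.), EtOH, 0 °C → rt
Reagents that add atoms: hydrogen peroxide, OO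
Why: Molybdate-catalysed oxidation of the sulfide through the sulfoxide to the sulfone; no alkene is present at this stage and the tertiary alcohol is inert.

**Step 10**
Reactants: 13 (2E,6E)-farnesol
Product: 14 tert-butyl(dimethyl){[(2E,6E)-3,7,11-trimethyldodeca-2,6,10-trien-1-yl]oxy}silane
Conditions: tert-butyldimethylsilyl chloride, imidazole, DMF, 0 °C → rt
Reagents that add atoms: tert-butyldimethylsilyl chloride, CC(C)(C)[Si](C)(C)Cl
Why: Silylation of the primary allylic alcohol; the silyl ether withstands allylic oxidation, bromination, the organolithium coupling and the desulfonylation, and is removed by fluoride at the end.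

**Step 11**
Reactants: 14 tert-butyl(dimethyl){[(2E,6E)-3,7,11-trimethyldodeca-2,6,10-trien-1-yl]oxy}silane
Product: 15 (2E,6E,10E)-12-{[tert-butyl(dimethyl)silyl]oxy}-2,6,10-trimethyldodeca-2,6,10-trien-1-ol
Conditions: SeO2 (cat.), t-BuOOH, salicylic acid (cat.), CH2Cl2, 0 °C → rt, stopped at partial conversion
Reagents that add atoms: tert-butyl hydroperoxide, CC(C)(C)OO (terminal oxidant; the oxygen atom is passed on through SeO2, O=[Se]=O)
Why: Catalytic SeO2 allylic oxidation (ene reaction, then [2,3]-sigmatropic shift): the terminal, most electron-rich trisubstituted alkene reacts, the mechanism delivers the hydroxyl to the methyl trans to the chain to give the E-alcohol, and the alkene next to the silyloxy group is deactivated; conversion is held back to limit over-oxidation.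

**Step 12**
Reactants: 15 (2E,6E,10E)-12-{[tert-butyl(dimethyl)silyl]oxy}-2,6,10-trimethyldodeca-2,6,10-trien-1-ol
Product: 16 {[(2E,6E,10E)-12-bromo-3,7,11-trimethyldodeca-2,6,10-trien-1-yl]oxy}(tert-butyl)dimethylsilane
Conditions: CBr4, PPh3, CH2Cl2, −20 → 0 °C; used directly
Reagents that add atoms: carbon tetrabromide, BrC(Br)(Br)Br
Why: Appel reaction: SN2 displacement of the alkoxyphosphonium ion by bromide at the primary allylic carbon keeps the E geometry, and the neutral conditions spare the silyl ether.

**Step 13**
Reactants: 12 (1S,2S)-2-[(benzenesulfonyl)methyl]-1,3,3-trimethylcyclohexan-1-ol; 16 {[(2E,6E,10E)-12-bromo-3,7,11-trimethyldodeca-2,6,10-trien-1-yl]oxy}(tert-butyl)dimethylsilane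
Product: 18 (1S,2S)-2-[(3E,7E,11E)-1-(benzenesulfonyl)-13-{[tert-butyl(dimethyl)silyl]oxy}-3,7,11-trimethyltrideca-3,7,11-trien-1-yl]-1,3,3-trimethylcyclohexan-1-ol (both epimers at the sulfonyl-bearing carbon), via dilithio dianion 17 (not isolated)
Conditions: n-BuLi (2.1 equiv), THF/DMPU, −78 → −40 °C; then 16, −78 → −20 °C; H2O
Reagents that add atoms: none
Why: Alkylation of an α-sulfonyl carbanion: the first equivalent of n-BuLi forms the tertiary lithium alkoxide and the second lithiates C13; the soft carbanion attacks the primary allylic bromide by SN2 without allylic transposition or loss of E geometry, while the hindered alkoxide should not compete at low temperature; the new centre at C13 is removed in step 14, and alkylations of sulfonylmethyl groups on 2,2,6-trisubstituted six-membered rings with allylic halides are the closest analogy.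

**Step 14**
Reactants: 18 (1S,2S)-2-[(3E,7E,11E)-1-(benzenesulfonyl)-13-{[tert-butyl(dimethyl)silyl]oxy}-3,7,11-trimethyltrideca-3,7,11-trien-1-yl]-1,3,3-trimethylcyclohexan-1-ol
Product: 19 (1S,2S)-2-[(3E,7E,11E)-13-{[tert-butyl(dimethyl)silyl]oxy}-3,7,11-trimethyltrideca-3,7,11-trien-1-yl]-1,3,3-trimethylcyclohexan-1-ol
Conditions: 6% Na(Hg), Na2HPO4, MeOH/THF, −20 °C
Reagents that add atoms: none
Why: Reductive desulfonylation by electron transfer from the amalgam, C–S cleavage and protonation at C13 by methanol; the sulfone is homoallylic, not allylic, so no alkene shifts, both epimers converge, and the buffer keeps the medium from turning strongly basic.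

**Step 15**
Reactants: 19 (1S,2S)-2-[(3E,7E,11E)-13-{[tert-butyl(dimethyl)silyl]oxy}-3,7,11-trimethyltrideca-3,7,11-trien-1-yl]-1,3,3-trimethylcyclohexan-1-ol
Product: 20 preluffariellolide A, (1S,2S)-2-[(3E,7E,11E)-13-hydroxy-3,7,11-trimethyltrideca-3,7,11-trien-1-yl]-1,3,3-trimethylcyclohexan-1-ol
Conditions: Bu4NF, THF, 0 °C → rt
Reagents that add atoms: none
Why: Fluoride cleavage of the silyl ether, driven by the Si–F bond; the non-acidic conditions leave the tertiary alcohol, the allylic alcohol and the alkenes intact.

## Compound list

1 | 2,3-dimethylfuran | Cc1occc1C | starting material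
2 | (2Z)-3-methyl-4-oxopent-2-enal | CC(=O)/C(C)=C\C=O | intermediate
3 | (2E)-3-methyl-4-oxopent-2-enal | CC(=O)/C(C)=C/C=O | intermediate
4 | 4-methylpenta-1,3-diene | CC(C)=CC=C | starting material
5 | (1S,6S)-6-acetyl-2,2,6-trimethylcyclohex-3-ene-1-carbaldehyde | O=C[C@H]1C(C)(C)C=CC[C@]1(C)C(C)=O | intermediate
6 | 1-[(1S,6S)-6-(hydroxymethyl)-1,5,5-trimethylcyclohex-3-en-1-yl]ethan-1-one | OC[C@H]1C(C)(C)C=CC[C@]1(C)C(C)=O | intermediate
7 | [(1S,6S)-6-acetyl-2,2,6-trimethylcyclohex-3-en-1-yl]methyl acetate | CC(=O)OC[C@H]1C(C)(C)C=CC[C@]1(C)C(C)=O | intermediate
8 | [(1S,2S)-2-acetyl-2,6,6-trimethylcyclohexyl]methyl acetate | CC(=O)OC[C@H]1C(C)(C)CCC[C@]1(C)C(C)=O | intermediate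
9 | (1S,2R)-2-[(acetyloxy)methyl]-1,3,3-trimethylcyclohexyl acetate | CC(=O)OC[C@H]1C(C)(C)CCC[C@]1(C)OC(C)=O | intermediate
10 | (1S,2R)-2-(hydroxymethyl)-1,3,3-trimethylcyclohexan-1-ol | OC[C@H]1C(C)(C)CCC[C@]1(C)O | intermediate
11 | (1S,2S)-1,3,3-trimethyl-2-[(phenylsulfanyl)methyl]cyclohexan-1-ol | c1ccccc1SC[C@H]1C(C)(C)CCC[C@]1(C)O | intermediate
12 | (1S,2S)-2-[(benzenesulfonyl)methyl]-1,3,3-trimethylcyclohexan-1-ol | O=S(=O)(C[C@H]1C(C)(C)CCC[C@]1(C)O)c1ccccc1 | intermediate
13 | (2E,6E)-farnesol | C/C(=C\CO)CC/C=C(\C)CCC=C(C)C | starting material
14 | tert-butyl(dimethyl){[(2E,6E)-3,7,11-trimethyldodeca-2,6,10-trien-1-yl]oxy}silane | C/C(=C\CO[Si](C)(C)C(C)(C)C)CC/C=C(\C)CCC=C(C)C | intermediate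
15 | (2E,6E,10E)-12-{[tert-butyl(dimethyl)silyl]oxy}-2,6,10-trimethyldodeca-2,6,10-trien-1-ol | C/C(=C\CO[Si](C)(C)C(C)(C)C)CC/C=C(\C)CC/C=C(\C)CO | intermediate
16 | {[(2E,6E,10E)-12-bromo-3,7,11-trimethyldodeca-2,6,10-trien-1-yl]oxy}(tert-butyl)dimethylsilane | C/C(=C\CO[Si](C)(C)C(C)(C)C)CC/C=C(\C)CC/C=C(\C)CBr | intermediate
17 | dilithium salt of 12: lithium (1S,2S)-2-[(benzenesulfonyl)(lithio)methyl]-1,3,3-trimethylcyclohexan-1-olate | O=S(=O)([CH-][C@H]1C(C)(C)CCC[C@]1(C)[O-])c1ccccc1.[Li+].[Li+] | intermediate
18 | (1S,2S)-2-[(3E,7E,11E)-1-(benzenesulfonyl)-13-{[tert-butyl(dimethyl)silyl]oxy}-3,7,11-trimethyltrideca-3,7,11-trien-1-yl]-1,3,3-trimethylcyclohexan-1-ol, both epimers at the sulfonyl-bearing carbon | C/C(=C\CO[Si](C)(C)C(C)(C)C)CC/C=C(\C)CC/C=C(\C)CC([C@H]1C(C)(C)CCC[C@]1(C)O)S(=O)(=O)c1ccccc1 | intermediate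
19 | (1S,2S)-2-[(3E,7E,11E)-13-{[tert-butyl(dimethyl)silyl]oxy}-3,7,11-trimethyltrideca-3,7,11-trien-1-yl]-1,3,3-trimethylcyclohexan-1-ol | C/C(=C\CO[Si](C)(C)C(C)(C)C)CC/C=C(\C)CC/C=C(\C)CC[C@H]1C(C)(C)CCC[C@]1(C)O | intermediate
20 | preluffariellolide A, (1S,2S)-2-[(3E,7E,11E)-13-hydroxy-3,7,11-trimethyltrideca-3,7,11-trien-1-yl]-1,3,3-trimethylcyclohexan-1-ol | C/C(=C\CO)CC/C=C(\C)CC/C=C(\C)CC[C@H]1C(C)(C)CCC[C@]1(C)O | target

The descriptor at C14 is S in 5–8, R in 9 and 10, and S again from 11 on. This reflects changes in substituent priority only; the spatial arrangement is the same throughout.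

## Step count and least certain steps

Total: 15 steps. Longest linear sequence: 12 steps (steps 1–9 and 13–15, from 1 to 20); the chain arm from 13 takes steps 10–12.

**Step 2 (key step).** The cycloaddition may be too slow, because the diene must reach the s-cis conformer against its cis-methyl group while both reacting carbons of the dienophile are hindered. The strongly acidic catalyst may instead start cationic oligomerisation of the diene, hetero-cycloaddition through the enal oxygen, or an ene reaction. Facial selection may be poor because this α-unsubstituted, β,β-disubstituted enal can bind the catalyst in more than one way.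
Fallback (catalytic induction replaced by resolution): from 3 and 4 the cycloaddition is run with the achiral Lewis acid Me2AlCl in CH2Cl2 at low temperature, or thermally under high pressure. This gives 5 as the racemate, that is, together with (1R,6R)-6-acetyl-2,2,6-trimethylcyclohex-3-ene-1-carbaldehyde F1. Reduction as in step 3 gives 6 together with 1-[(1R,6R)-6-(hydroxymethyl)-1,5,5-trimethylcyclohex-3-en-1-yl]ethan-1-one F2. Esterification of the mixture with (S)-2-methoxy-2-phenylacetic acid (N,N'-dicyclohexylcarbodiimide, 4-(dimethylamino)pyridine) gives the diastereomers [(1S,6S)-6-acetyl-2,2,6-trimethylcyclohex-3-en-1-yl]methyl (2S)-2-methoxy-2-phenylacetate F3 and [(1R,6R)-6-acetyl-2,2,6-trimethylcyclohex-3-en-1-yl]methyl (2S)-2-methoxy-2-phenylacetate F4, which are separated by chromatography or crystallisation. Methanolysis of F3 (K2CO3, MeOH) returns 6, and the route continues at step 4.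

**Step 13.** C-alkylation at the hindered, dianionic carbanion may be slow, so that proton transfer, O-alkylation at the alkoxide or base-induced decomposition of the allylic bromide take over; aggregation of the dianion may also leave C13 incompletely lithiated.
Fallback (monoanion of a protected substrate): from 12, silylation with Et3SiOSO2CF3 and 2,6-lutidine gives triethyl{[(1S,2S)-2-[(benzenesulfonyl)methyl]-1,3,3-trimethylcyclohexyl]oxy}silane F5. One equivalent of n-BuLi and then 16 give tert-butyl{[(2E,6E,10E)-13-(benzenesulfonyl)-3,7,11-trimethyl-13-{(1S,2S)-2,6,6-trimethyl-2-[(triethylsilyl)oxy]cyclohexyl}trideca-2,6,10-trien-1-yl]oxy}dimethylsilane F6. Na(Hg) in buffered methanol gives tert-butyl(dimethyl){[(2E,6E,10E)-3,7,11-trimethyl-13-{(1S,2S)-2,6,6-trimethyl-2-[(triethylsilyl)oxy]cyclohexyl}trideca-2,6,10-trien-1-yl]oxy}silane F7, and Bu4NF removes both silyl groups to reach 20 directly.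

**Step 8.** Displacement at the β-branched C13 may be so slow that the alkoxyphosphonium ion is diverted, for instance into ring-opening fragmentation driven by the free tertiary hydroxyl, or into elimination.
Fallback (C–S bond made by carbonyl chemistry, not by substitution): from 5, hydrogenation (H2, Pd/C, EtOAc) gives (1S,2S)-2-acetyl-2,6,6-trimethylcyclohexane-1-carbaldehyde F8. Reductive thioetherification of the aldehyde (PhSH, Et3SiH, CF3CO2H, CH2Cl2, 0 °C) gives 1-{(1S,2S)-1,3,3-trimethyl-2-[(phenylsulfanyl)methyl]cyclohexyl}ethan-1-one F9. Excess buffered CF3CO3H oxidises the sulfide to the sulfone and carries out the Baeyer–Villiger step in the same flask, giving (1S,2S)-2-[(benzenesulfonyl)methyl]-1,3,3-trimethylcyclohexyl acetate F10. LiAlH4 at 0 °C removes the acetate and returns the route at 12. The point to watch is epimerisation at C14 through the thionium ion, and the ketone must stay out of thioketal formation.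

**Step 1.** Bromination of the free furan α-position may compete with oxidative opening, the cis-to-trans isomerisation of the trisubstituted alkene may stop short, and the small, electrophilic enal may be lost by oligomerisation or on concentration.
Fallback (olefination in place of furan oxidation): 3 is made directly by Wittig reaction of butane-2,3-dione, used in excess, with (triphenylphosphoranylidene)acetaldehyde in CH2Cl2 at rt. This does not set out from a numbered compound but replaces 1 as starting material, and it comes back to the route at 3.

## Further compounds

F1 | step 2 | (1R,6R)-6-acetyl-2,2,6-trimethylcyclohex-3-ene-1-carbaldehyde | O=C[C@@H]1C(C)(C)C=CC[C@@]1(C)C(C)=O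
F2 | step 2 | 1-[(1R,6R)-6-(hydroxymethyl)-1,5,5-trimethylcyclohex-3-en-1-yl]ethan-1-one | OC[C@@H]1C(C)(C)C=CC[C@@]1(C)C(C)=O
F3 | step 2 | [(1S,6S)-6-acetyl-2,2,6-trimethylcyclohex-3-en-1-yl]methyl (2S)-2-methoxy-2-phenylacetate | CO[C@H](C(=O)OC[C@H]1C(C)(C)C=CC[C@]1(C)C(C)=O)c1ccccc1
F4 | step 2 | [(1R,6R)-6-acetyl-2,2,6-trimethylcyclohex-3-en-1-yl]methyl (2S)-2-methoxy-2-phenylacetate | CO[C@H](C(=O)OC[C@@H]1C(C)(C)C=CC[C@@]1(C)C(C)=O)c1ccccc1
F5 | step 13 | triethyl{[(1S,2S)-2-[(benzenesulfonyl)methyl]-1,3,3-trimethylcyclohexyl]oxy}silane | O=S(=O)(C[C@H]1C(C)(C)CCC[C@]1(C)O[Si](CC)(CC)CC)c1ccccc1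
F6 | step 13 | tert-butyl{[(2E,6E,10E)-13-(benzenesulfonyl)-3,7,11-trimethyl-13-{(1S,2S)-2,6,6-trimethyl-2-[(triethylsilyl)oxy]cyclohexyl}trideca-2,6,10-trien-1-yl]oxy}dimethylsilane, both epimers at the sulfonyl-bearing carbon | C/C(=C\CO[Si](C)(C)C(C)(C)C)CC/C=C(\C)CC/C=C(\C)CC([C@H]1C(C)(C)CCC[C@]1(C)O[Si](CC)(CC)CC)S(=O)(=O)c1ccccc1
F7 | step 13 | tert-butyl(dimethyl){[(2E,6E,10E)-3,7,11-trimethyl-13-{(1S,2S)-2,6,6-trimethyl-2-[(triethylsilyl)oxy]cyclohexyl}trideca-2,6,10-trien-1-yl]oxy}silane | C/C(=C\CO[Si](C)(C)C(C)(C)C)CC/C=C(\C)CC/C=C(\C)CC[C@H]1C(C)(C)CCC[C@]1(C)O[Si](CC)(CC)CC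
F8 | step 8 | (1S,2S)-2-acetyl-2,6,6-trimethylcyclohexane-1-carbaldehyde | O=C[C@H]1C(C)(C)CCC[C@]1(C)C(C)=O
F9 | step 8 | 1-{(1S,2S)-1,3,3-trimethyl-2-[(phenylsulfanyl)methyl]cyclohexyl}ethan-1-one | c1ccccc1SC[C@H]1C(C)(C)CCC[C@]1(C)C(C)=O
F10 | step 8 | (1S,2S)-2-[(benzenesulfonyl)methyl]-1,3,3-trimethylcyclohexyl acetate | O=S(=O)(C[C@H]1C(C)(C)CCC[C@]1(C)OC(C)=O)c1ccccc1
F0 | step 1 | none | none
A1 | alternative 1 | [(2,6-dimethylcyclohexa-2,5-dien-1-yl)methoxy]tri(propan-2-yl)silane | CC(C)[Si](C(C)C)(C(C)C)OCC1C(C)=CCC=C1C
A2 | alternative 1 | mono-epoxide of A1 at one trisubstituted alkene, oxirane oxygen trans to the CH2OSi group | CC(C)[Si](C(C)C)(C(C)C)OC[C@H]1C(C)=CC[C@@H]2O[C@]12C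
A3 | alternative 2 | (2E)-5-[(1S,2S)-2-hydroxy-2,6,6-trimethylcyclohexyl]-3-methylpent-2-en-1-yl trihydrogen diphosphate | C/C(=C\COP(=O)(O)OP(=O)(O)O)CC[C@H]1C(C)(C)CCC[C@]1(C)O
A4 | alternative 2 | isopentenyl diphosphate (3-methylbut-3-en-1-yl trihydrogen diphosphate) | CC(=C)CCOP(=O)(O)OP(=O)(O)O
A5 | alternative 2 | preluffariellolide A 1-diphosphate | C/C(=C\COP(=O)(O)OP(=O)(O)O)CC/C=C(\C)CC/C=C(\C)CC[C@H]1C(C)(C)CCC[C@]1(C)O
A6 | alternative 3 | 3,3-dimethyl-7-oxooctanal | O=CCC(C)(C)CCCC(C)=O
A7 | alternative 3 | (1S,2S)-2-hydroxy-2,6,6-trimethylcyclohexane-1-carbaldehyde | O=C[C@H]1C(C)(C)CCC[C@]1(C)O
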